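**Retrosynthetic overview**
- The target is a (2S)-flavanone: ring A (phloroglucinol core), ring C (pyranone), ring B (benzene) and ring D (2H-pyran of the chromene). Rings A and B are bought.
- Rings D and C are both opened in the last disconnection, giving an acyclic, unprotected 2′,4′,6′-trihydroxy-3′,5′-diprenylchalcone whose ring B carries a 1,1-dimethylpropargyl ether.
- Forward, in one flask: gold-catalysed hydroarylation closes ring D, then a chiral thiourea-catalysed oxa-Michael addition closes ring C and sets C2.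
- The chalcone comes from a Claisen–Schmidt condensation of diprenylphloroacetophenone with 4-(1,1-dimethylpropargyloxy)benzaldehyde. These come from phloroacetophenone plus prenyl bromide, and from 4-hydroxybenzaldehyde plus 3-chloro-3-methylbut-1-yne.
- Ring order: A and B (bought), then D, then C.

In step 4, whichever pseudo-enantiomer of the thiourea gives the (2S) product is meant. The sense is checked by chiral HPLC/CD.

**Route**

Step 1
Reactants: 1 2′,4′,6′-trihydroxyacetophenone (phloroacetophenone); 2 prenyl bromide (1-bromo-3-methylbut-2-ene, 2.1 equiv)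
Product: 4 1-[2,4,6-trihydroxy-3,5-bis(3-methylbut-2-en-1-yl)phenyl]ethan-1-one, via monoprenyl ketone 3 (not isolated)
Conditions: 10% aq. KOH, 0 °C to 23 °C; acidify; chromatography
Reagents that add atoms: none
Why: Phenolate C-alkylation (electrophilic prenylation of the phloroglucinolate) in water, where hydrogen bonding shields the oxygens, so the two free ring carbons are alkylated in turn through 3; no stereocentre is formed.

Step 2
Reactants: 5 4-hydroxybenzaldehyde; 6 3-chloro-3-methylbut-1-yne (1.5 equiv)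
Product: 7 4-[(2-methylbut-3-yn-2-yl)oxy]benzaldehyde
Conditions: K2CO3, KI (cat.), CuI (cat.), acetone, reflux
Reagents that add atoms: none
Why: Copper-assisted propargylic O-alkylation (Williamson-type etherification through a copper acetylide) of the acidic para-formylphenol by the tertiary chloride outcompetes elimination; no stereocentre is formed.

Step 3
Reactants: 4 1-[2,4,6-trihydroxy-3,5-bis(3-methylbut-2-en-1-yl)phenyl]ethan-1-one; 7 4-[(2-methylbut-3-yn-2-yl)oxy]benzaldehyde
Product: 9 (E)-3-{4-[(2-methylbut-3-yn-2-yl)oxy]phenyl}-1-[2,4,6-trihydroxy-3,5-bis(3-methylbut-2-en-1-yl)phenyl]prop-2-en-1-one, via aldol adduct 8 (not isolated)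
Conditions: LiN(SiMe3)2 (4.2 equiv), THF, −78 °C; add 7, −78 °C to 23 °C; cold 1 M HCl quench to pH 4; fast chromatography
Reagents that add atoms: none
Why: Claisen–Schmidt aldol condensation through the tetralithiated ketone (three phenoxides plus the enolate), so the phenols need no protection; aldolate 8 eliminates by E1cB to the (E)-enone, and the cold quench avoids premature ring closure.

Step 4 (key step)
Reactants: 9 (E)-3-{4-[(2-methylbut-3-yn-2-yl)oxy]phenyl}-1-[2,4,6-trihydroxy-3,5-bis(3-methylbut-2-en-1-yl)phenyl]prop-2-en-1-one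
Product: 11 (2S)-5,7-dihydroxy-2-(2,2-dimethyl-2H-chromen-6-yl)-6,8-bis(3-methylbut-2-en-1-yl)-2,3-dihydro-4H-chromen-4-one (target), via chromene chalcone 10 (not isolated)
Conditions: Ph3PAuNTf2 (3 mol%), CH2Cl2 (0.03 M), 23 °C, 2 h; then PhMe, −20 °C, N-[3,5-bis(trifluoromethyl)phenyl]-N′-(6′-methoxycinchonan-9-yl)thiourea (C29H28F6N4OS, 20 mol%; 9-epi-quinidine or 9-epi-quinine series, whichever gives (2S)-11), 48 h; cold aq. citric acid quench; chromatography, recrystallisation to raise ee
Reagents that add atoms: none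
Why: Proposed new method: silver-free cationic monovalent gold activates the terminal alkyne for 6-endo-dig hydroarylation at the ring B carbon ortho to the ether oxygen (closest known type: gold-catalysed cyclisation of aryl propargyl ethers to 2H-chromenes), closing ring D to give 10 at room temperature, where the chalcone stays open; the added thiourea then sequesters the gold and catalyses the intramolecular oxa-Michael addition (closest known type: bifunctional cinchona-thiourea cyclisation of 2′-hydroxychalcones to flavanones), the quinuclidine deprotonating one of the two equivalent ortho phenols while the thiourea hydrogen-bonds the enone carbonyl, so the oxygen is delivered to one face of the β-carbon and C2 is set as S under kinetic control in the last bond-forming event.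

**Compound list**
1 | 2′,4′,6′-trihydroxyacetophenone | CC(=O)c1c(O)cc(O)cc1O | starting material
2 | prenyl bromide (1-bromo-3-methylbut-2-ene) | CC(C)=CCBr | starting material
3 | 1-[2,4,6-trihydroxy-3-(3-methylbut-2-en-1-yl)phenyl]ethan-1-one (monoprenyl ketone, not isolated) | CC(=O)c1c(O)cc(O)c(CC=C(C)C)c1O | intermediate
4 | 1-[2,4,6-trihydroxy-3,5-bis(3-methylbut-2-en-1-yl)phenyl]ethan-1-one | CC(=O)c1c(O)c(CC=C(C)C)c(O)c(CC=C(C)C)c1O | intermediate
5 | 4-hydroxybenzaldehyde | O=Cc1ccc(O)cc1 | starting material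
6 | 3-chloro-3-methylbut-1-yne | CC(C)(Cl)C#C | starting material
7 | 4-[(2-methylbut-3-yn-2-yl)oxy]benzaldehyde | O=Cc1ccc(OC(C)(C)C#C)cc1 | intermediate
8 | racemic 3-hydroxy-3-{4-[(2-methylbut-3-yn-2-yl)oxy]phenyl}-1-[2,4,6-trihydroxy-3,5-bis(3-methylbut-2-en-1-yl)phenyl]propan-1-one (aldol adduct, present as its lithium salt, not isolated) | CC(C)=CCc1c(O)c(CC=C(C)C)c(O)c(C(=O)CC(O)c2ccc(OC(C)(C)C#C)cc2)c1O | intermediate
9 | (E)-3-{4-[(2-methylbut-3-yn-2-yl)oxy]phenyl}-1-[2,4,6-trihydroxy-3,5-bis(3-methylbut-2-en-1-yl)phenyl]prop-2-en-1-one | CC(C)=CCc1c(O)c(CC=C(C)C)c(O)c(C(=O)/C=C/c2ccc(OC(C)(C)C#C)cc2)c1O | intermediate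
10 | (E)-3-(2,2-dimethyl-2H-chromen-6-yl)-1-[2,4,6-trihydroxy-3,5-bis(3-methylbut-2-en-1-yl)phenyl]prop-2-en-1-one (chromene chalcone, not isolated) | CC(C)=CCc1c(O)c(CC=C(C)C)c(O)c(C(=O)/C=C/c2ccc3OC(C)(C)C=Cc3c2)c1O | intermediate
11 | (2S)-5,7-dihydroxy-2-(2,2-dimethyl-2H-chromen-6-yl)-6,8-bis(3-methylbut-2-en-1-yl)-2,3-dihydro-4H-chromen-4-one | CC(C)=CCc1c(O)c(CC=C(C)C)c2c(c1O)C(=O)C[C@@H](c1ccc3c(c1)C=CC(C)(C)O3)O2 | target

**Step count and risks**
Total steps: 4. Longest linear sequence: 3 (steps 1, 3, 4).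

Most likely to fail, in this order:

Step 4. The gold stage may be disturbed by the prenyl/phenol pairs or slowed by the electron-poor ring B, and the enantioselectivity of the oxa-Michael stage on an unactivated, triply phenolic chalcone is uncertain. Fallback, setting out from 9 and coming back at 11: both rings are still closed together, but thermally and without stereocontrol, and the enantiomers are then separated. Compound 9 is heated in degassed PhNEt2 or DMF at 130–150 °C, then NaOAc, EtOH, 60 °C. Aryl propargyl ether Claisen rearrangement, 1,5-hydrogen shift and oxa-6π electrocyclisation build ring D via 10, and the 2′-hydroxychalcone closes ring C. This gives racemic 5,7-dihydroxy-2-(2,2-dimethyl-2H-chromen-6-yl)-6,8-bis(3-methylbut-2-en-1-yl)-2,3-dihydro-4H-chromen-4-one F5. Preparative HPLC on an amylose tris(3,5-dimethylphenylcarbamate) phase delivers 11. The unwanted (2R)-5,7-dihydroxy-2-(2,2-dimethyl-2H-chromen-6-yl)-6,8-bis(3-methylbut-2-en-1-yl)-2,3-dihydro-4H-chromen-4-one F6 is re-racemised through the chalcone (NaOAc, EtOH, reflux) and resolved again.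

Step 3. The polyanion may condense sluggishly, or the 2′,6′-dihydroxychalcone may close to racemic flavanone on work-up. Fallback, setting out from 4 and coming back at 9: the phenols are masked. Compound 4 with chloromethyl methyl ether (COCCl, 2.2 equiv) and iPr2NEt in CH2Cl2 gives 1-[2-hydroxy-4,6-bis(methoxymethoxy)-3,5-bis(3-methylbut-2-en-1-yl)phenyl]ethan-1-one F3. A classical Claisen–Schmidt condensation with 7 (KOH, EtOH–H2O, 23 °C) gives (E)-1-[2-hydroxy-4,6-bis(methoxymethoxy)-3,5-bis(3-methylbut-2-en-1-yl)phenyl]-3-{4-[(2-methylbut-3-yn-2-yl)oxy]phenyl}prop-2-en-1-one F4. Brief acetal cleavage (HCl, MeOH, 23 °C, short contact time) returns 9.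

Step 1. Direct C-prenylation gives mono-, di-, geminal and O-alkylated products, so the yield of 4 is low. Fallback, setting out from 1 and coming back at 4: the prenyl groups are delivered by oxygen-to-carbon transfer. Compound 1 is bis-O-alkylated with 6 (K2CO3, KI, CuI, acetone, reflux); the third hydroxyl stays locked in its hydrogen bond to the ketone. This gives 1-{2-hydroxy-4,6-bis[(2-methylbut-3-yn-2-yl)oxy]phenyl}ethan-1-one F1. Semi-hydrogenation (H2, Pd/CaCO3 poisoned with Pb(OAc)2, quinoline, EtOAc) gives 1-{2-hydroxy-4,6-bis[(2-methylbut-3-en-2-yl)oxy]phenyl}ethan-1-one F2. Heating (PhNEt2, 110–130 °C) triggers two aromatic Claisen rearrangements, with a para-Claisen/Cope shift where the ortho carbon is already taken. These place the prenyl groups on the only two free ring carbons and return 4.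

**Further compounds**
F1 | step 1 | 1-{2-hydroxy-4,6-bis[(2-methylbut-3-yn-2-yl)oxy]phenyl}ethan-1-one | CC(=O)c1c(O)cc(OC(C)(C)C#C)cc1OC(C)(C)C#C
F2 | step 1 | 1-{2-hydroxy-4,6-bis[(2-methylbut-3-en-2-yl)oxy]phenyl}ethan-1-one | CC(=O)c1c(O)cc(OC(C)(C)C=C)cc1OC(C)(C)C=C
F3 | step 3 | 1-[2-hydroxy-4,6-bis(methoxymethoxy)-3,5-bis(3-methylbut-2-en-1-yl)phenyl]ethan-1-one | CC(=O)c1c(O)c(CC=C(C)C)c(OCOC)c(CC=C(C)C)c1OCOC
F4 | step 3 | (E)-1-[2-hydroxy-4,6-bis(methoxymethoxy)-3,5-bis(3-methylbut-2-en-1-yl)phenyl]-3-{4-[(2-methylbut-3-yn-2-yl)oxy]phenyl}prop-2-en-1-one | CC(C)=CCc1c(O)c(C(=O)/C=C/c2ccc(OC(C)(C)C#C)cc2)c(OCOC)c(CC=C(C)C)c1OCOC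
F5 | step 4 | racemic 5,7-dihydroxy-2-(2,2-dimethyl-2H-chromen-6-yl)-6,8-bis(3-methylbut-2-en-1-yl)-2,3-dihydro-4H-chromen-4-one | CC(C)=CCc1c(O)c(CC=C(C)C)c2c(c1O)C(=O)CC(c1ccc3c(c1)C=CC(C)(C)O3)O2
F6 | step 4 | (2R)-5,7-dihydroxy-2-(2,2-dimethyl-2H-chromen-6-yl)-6,8-bis(3-methylbut-2-en-1-yl)-2,3-dihydro-4H-chromen-4-one | CC(C)=CCc1c(O)c(CC=C(C)C)c2c(c1O)C(=O)C[C@H](c1ccc3c(c1)C=CC(C)(C)O3)O2
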